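At the first reading, 0.417 d after the start, the birch flask, in which Z and J with the catalyst G give Q and L, already holds 54% of Q against 3% of L, and the quick number can be taken from that pair.

| flask | Z | J | G | remark | time |
|---|---|---|---|---|---|
| birch | 0.30 M | 0.315 M | 0.30 mM | the very flask that is asked about, followed so far |  |
| flask | 0.30 M | 0.315 M | 0.30 mM |  | 15 d |

birch run (percent of the Z charged)

| time / d | Q / % | L / % |
|---|---|---|
| 0.417 | 54 | 3 |
| 1.25 | 69 | 9 |
| 2.00 | 74 | 8 |
| 3.00 | 78 | 12 |
| 5.00 | 76 | 10 |
| 6.00 | 79 | 12 |
| 8.00 | 75 | 14 |

(each reading ± 1.5 percentage points)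

- the numbers in the tables scatter with a standard deviation of 1.5 percentage points
- a reading or a percentage of Q counts all its forms, free or not

- share of Q in Q plus L at 6.0 min
- share of Q in Q plus L at 6.0 h
- share of Q in Q plus L at 15 d

The hunch of a level start makes a good zero of the scale: two routes of equal speed give one Q per L, a share of half. The birch flask stands far from that zero, with 18.0 Q per L at the first reading. This is the selectivity factor, Q formed per L formed at the earliest reading, and it turns into a share as factor over factor plus one, here 94.7%. It is a loose reading, since L one scatter higher gives a factor of 12.0. The share then drifts down, to 84.3% at 8.00 d, so this reckoning puts 15 d under 84.3%. Both 6.0 min and 6.0 h lie before the first reading, so it carries the factor back and puts both near 94.7%.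

The forecast gave 97%, 95.5% and 83%, and granted that “a parallel route can't be excluded”.

The flask gives 92.2%, 90.4% and 80.8%.

    E ⇌ Q, rate k1*(cs1 - [Q]) while solid is left; crystals form when [Q] > cs1 (solubility = 9.40 mM, k = 1.61 /h)
    Q + G ⇌ D + G, rate k2*[G]*[Q] forward; the back reaction follows from the equilibrium constant (K = 2.00, k = 479 /M/h)
    Z + J ⇌ L (K = 270 /M, k = 0.0436 /M/h)
    Z + J ⇌ Q (K = 25.0 /M, k = 0.523 /M/h)
    Q + G ⇌ L + G, rate k5*[G]*[Q] forward; the back reaction follows from the equilibrium constant (k = 38.6 /M/h)

The share of 92.2% at 6.0 min means a factor of 11.8, lower than the 18.0 read and close to the 12.0 that one scatter in L allows. The direct loss of Z and J to L is the main reason the early share falls short of complete: with that route taken away, the flask stands at 99.9% at 6.0 min instead of 92.2%. The neighbour flask with 1.2 M of Z keeps that factor, its share at 6.0 min being 92.2%.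

Readings and results were computed with constants of no real substance; the scatter is artificial.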